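**Plan**

Rings: A = benzo ring of the naphthalenone, B = six-membered ketone ring, C = furan, D = seven-membered hydroxytropone ring, E = benzo ring on D.
Cuts, in retrosynthetic order: (1) the furan–isobutenyl bond (Suzuki–Miyaura, bromide 11 from C–H bromination of 10); (2) the bond between the furan α-carbon and the ortho carbon of ring A, which opens ring B to the plain phenyl ketone 8.
Then (3) ring D at the bond between its enolised carbonyl carbon and the benzoyl-bearing carbon (Dieckmann-type Claisen) and at the furan C-4–CH2 bond (Pd α-arylation of acetophenone); (4) the furan C-3–carbonyl bond (furyllithium plus phthalic anhydride).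
Forward: ring C is bought as 3,4-dibromofuran and ring E comes with phthalic anhydride; ring D closes in step 3, ring B in step 4, and the side chain is joined last (steps 5 and 6).
Enabling feature: in 8 (C-1 and C-3 furan CH, C-4 ketone, C-9 C–OH, C-10 benzoyl-bearing carbon, C-10a furan carbon) the C-9/C-10/benzoyl 1,3-diketone is a chelated enol, so C-1=C-10a, the enol C-10=C(OH) and the phenyl ring form a cis-stilbene hexatriene; a dehydrogenative 6π photocyclization can therefore join an unfunctionalised phenyl ketone to the furan C–H.
Stereochemistry: the target has no stereocentre and its alkene carries two identical methyl groups; the two sp3 centres of the transient trans-dihydro intermediate 9 are lost on aromatisation.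

Key step: step 4

Remark: radermachol is drawn as the ring B ketone/ring D enol tautomer. Step 4 first gives the naphthol/ring D ketone tautomer, which interconverts with it by proton shift along the hydrogen bond; the two are treated as one compound, and 10, 11 and 13 are written in the tautomeric form of the target.

**Route**

Step 1
Reactants: 1 3,4-dibromofuran; 2 phthalic anhydride
Product: 4 2-(4-bromofuran-3-carbonyl)benzoic acid, via 3-bromo-4-lithiofuran 3 (not isolated)
Conditions: n-BuLi (1.0 equiv), Et2O, −78 °C; cannulate into 2 (1.2 equiv), THF, −78 °C to −20 °C; 1 M HCl
Reagents that add atoms: none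
Why: Bromine–lithium exchange should give the 3-furyllithium, which neither migrates to the α-position nor loses LiBr at −78 °C, and inverse addition to the anhydride (nucleophilic acyl substitution) should stop at the keto carboxylate because the ring-opened carboxylate shields the new ketone.

Step 2
Reactants: 4 2-(4-bromofuran-3-carbonyl)benzoic acid
Product: 5 methyl 2-(4-bromofuran-3-carbonyl)benzoate
Conditions: MeI, K2CO3, DMF, rt
Reagents that add atoms: iodomethane, CI
Why: SN2 O-alkylation of the potassium carboxylate should give the open methyl ester and not the cyclic pseudo-ester that acid-catalysed esterification of 2-aroylbenzoic acids can give.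

Step 3
Reactants: 5 methyl 2-(4-bromofuran-3-carbonyl)benzoate; 6 acetophenone
Product: 8 10-benzoyl-9-hydroxy-4H-benzo[5,6]cyclohepta[1,2-c]furan-4-one, via phenacylfuran keto ester 7 (not isolated)
Conditions: 6 (1.3 equiv), Pd2(dba)3 (2.5 mol %), Xantphos (6 mol %), K3PO4 (2.5 equiv), toluene, 90 °C; then KOtBu (2.2 equiv), THF, 0 °C to rt; 1 M HCl
Reagents that add atoms: none
Why: Palladium-catalysed ketone α-arylation (Buchwald–Hartwig type) should couple the acetophenone enolate with the 3-bromofuran under the mild base K3PO4, which tolerates the ketone and ester, and KOtBu should then drive the Dieckmann-type intramolecular Claisen closure of ring D to the stabilised triketone enolate.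

Step 4
Reactants: 8 10-benzoyl-9-hydroxy-4H-benzo[5,6]cyclohepta[1,2-c]furan-4-one
Product: 10 nor-radermachol, via trans-dihydro intermediate 9 (not isolated)
Conditions: hν (365 nm), I2 (1.1 equiv), propylene oxide (50 equiv), degassed toluene (2 mM), Ar, rt
Reagents that add atoms: none
Why: Proposed new method: the exocyclic enol tautomer of 8, C-10=C(OH)Ph hydrogen-bonded to the C-9 carbonyl, holds the phenyl ring cis to the furan, so furan C-1=C-10a, the enol C=C and one phenyl C=C make a cis-stilbene-type hexatriene that on excitation should close by a photochemically allowed conrotatory 6π electrocyclization (ring B formed in 6π-electrocyclic mode) to the trans-dihydro intermediate 9. Iodine then removes the two hydrogens (as 2 HI, trapped by propylene oxide), and the naphthol so formed is the proton tautomer of 10. The closest known reaction type is the Mallory oxidative photocyclization of stilbenes, of 3-styrylfurans to naphtho[1,2-b]furans and of α-alkoxystilbenes; a hydrogen-bonded 1,3-diketone enol as the central double bond is the part without precedent. No stereocentre has to be controlled, since both sp3 centres of 9 are aromatised. The step needs site selectivity, which the substrate secures: C-1 is the only unsubstituted carbon next to C-10a, the two phenyl ortho positions are equivalent, and the hydrogen bond fixes the productive enol geometry. Iodine under argon is used in place of oxygen to keep singlet oxygen away from the furan.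

Step 5
Reactants: 10 nor-radermachol
Product: 11 bromo-nor-radermachol
Conditions: NBS (1.05 equiv), DMF, 0 °C to rt, dark
Reagents that add atoms: N-bromosuccinimide, O=C1CCC(=O)N1Br
Why: Electrophilic aromatic bromination should go to the only remaining furan C–H (the α-position next to oxygen), since every other position of the naphthofuran part is substituted and both benzo rings are deactivated by carbonyl groups.

Step 6
Reactants: 11 bromo-nor-radermachol; 12 4,4,5,5-tetramethyl-2-(2-methylprop-1-enyl)-1,3,2-dioxaborolane
Product: 13 radermachol
Conditions: 12 (1.5 equiv), Pd(PPh3)4 (5 mol %), K2CO3 (3 equiv), 1,4-dioxane/H2O, 80 °C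
Reagents that add atoms: none
Why: Suzuki–Miyaura coupling: the 2-bromofuran next to an acyl group should add readily to zerovalent palladium and the alkenyl pinacol boronate should transmetalate under aqueous carbonate, the extra base covering the acidic enol.

**Compound list**

1 | 3,4-dibromofuran | Brc1cocc1Br | starting material
2 | phthalic anhydride | O=C1OC(=O)c2ccccc12 | starting material
3 | 3-bromo-4-lithiofuran (not isolated) | [Li]c1cocc1Br | intermediate
4 | 2-(4-bromofuran-3-carbonyl)benzoic acid | OC(=O)c1ccccc1C(=O)c1cocc1Br | intermediate
5 | methyl 2-(4-bromofuran-3-carbonyl)benzoate | COC(=O)c1ccccc1C(=O)c1cocc1Br | intermediate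
6 | acetophenone | CC(=O)c1ccccc1 | starting material
7 | methyl 2-[4-(2-oxo-2-phenylethyl)furan-3-carbonyl]benzoate (phenacylfuran keto ester, not isolated) | COC(=O)c1ccccc1C(=O)c1cocc1CC(=O)c1ccccc1 | intermediate
8 | 10-benzoyl-9-hydroxy-4H-benzo[5,6]cyclohepta[1,2-c]furan-4-one (enol form of the triketone; furan fused through its 3,4-bond to a benzo-fused seven-membered ring) | O=C1c2ccccc2C(O)=C(C(=O)c2ccccc2)c2cocc12 | intermediate
9 | trans-dihydro intermediate: 8 with a new bond between furan C-1 and a phenyl ortho carbon, both sp3 CH with the two hydrogens trans (racemic, not isolated) | OC1=C2C=CC=C[C@@H]2[C@H]2OC=C3C(=O)c4ccccc4C(=O)C1=C32 | intermediate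
10 | nor-radermachol (radermachol with H in place of the 2-methylprop-1-enyl group) | c1oc2c3c(c(O)c4ccccc4c(=O)c13)C(=O)c1ccccc1-2 | intermediate
11 | bromo-nor-radermachol (10 with Br on the furan α-carbon) | Brc1oc2c3c(c(O)c4ccccc4c(=O)c13)C(=O)c1ccccc1-2 | intermediate
12 | 4,4,5,5-tetramethyl-2-(2-methylprop-1-enyl)-1,3,2-dioxaborolane | CC(C)=CB1OC(C)(C)C(C)(C)O1 | starting material
13 | radermachol | CC(C)=Cc1oc2c3c(c(O)c4ccccc4c(=O)c13)C(=O)c1ccccc1-2 | target

**Summary**

Total step count: 6. Longest linear sequence: 6 steps (1 to 13).

Steps most likely to fail:

Step 4. Radiationless decay of the hydrogen-bonded enol (excited-state proton transfer, twisting about the enol double bond) may outrun the electrocyclization, or iodine may attack the enolic carbon in the dark. The ring would then be closed by a known palladium-catalysed intramolecular direct arylation. The fallback sets out from 5. α-Arylation with 1-(2-chlorophenyl)ethanone (CC(=O)c1ccccc1Cl) under the first-stage conditions of step 3, which should leave the aryl chloride untouched at 90 °C, gives methyl 2-{4-[2-(2-chlorophenyl)-2-oxoethyl]furan-3-carbonyl}benzoate F1. KOtBu cyclises it to 10-(2-chlorobenzoyl)-9-hydroxy-4H-benzo[5,6]cyclohepta[1,2-c]furan-4-one F2. Pd(OAc)2, PCy3·HBF4, K2CO3, DMA, 130 °C then joins the chloride-bearing carbon to furan C-1 by concerted metalation–deprotonation and reductive elimination. The fallback comes back to the route at 10.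

Step 5. The electrophile may go to the enolic carbon of the 1,3-diketone, or substitution at the acyl-deactivated furan position may be too slow. Halogenation is then replaced by a C–H palladation that selects by acidity and not by nucleophilicity. The fallback sets out from 10: 1-bromo-2-methylprop-1-ene (CC(C)=CBr), Pd(OAc)2, KOAc, DMA, 110 °C should alkenylate the furan α C–H directly by concerted metalation–deprotonation at the C–H flanked by the ring oxygen and the acyl-bearing carbon. It comes back at 13, leaving out 11 and step 6, and makes no new compound.

Step 3. Aldol addition of the acetophenone enolate to the diaryl ketone of 5, followed by lactonisation of the alkoxide onto the neighbouring ester (phthalide formation), may outrun the cross-coupling. The two-carbon unit is then brought in without an enolate. The fallback sets out from 5: Sonogashira coupling with phenylacetylene (C#Cc1ccccc1; PdCl2(PPh3)2, CuI, Et3N, 60 °C) gives methyl 2-[4-(phenylethynyl)furan-3-carbonyl]benzoate F3. Hydration with a cationic monovalent gold catalyst (Ph3PAuCl, AgOTf, wet 1,4-dioxane, 60 °C) is directed by the neighbouring ketone: 6-endo attack of the carbonyl oxygen on the phenyl-bearing alkyne carbon, then opening of the pyrylium-type intermediate by water, places the new carbonyl next to phenyl. The fallback comes back at 7, now isolated, which the KOtBu stage of step 3 converts into 8.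

Further compounds
F1 | step 4 | methyl 2-{4-[2-(2-chlorophenyl)-2-oxoethyl]furan-3-carbonyl}benzoate | COC(=O)c1ccccc1C(=O)c1cocc1CC(=O)c1ccccc1Cl
F2 | step 4 | 10-(2-chlorobenzoyl)-9-hydroxy-4H-benzo[5,6]cyclohepta[1,2-c]furan-4-one | O=C1c2ccccc2C(O)=C(C(=O)c2ccccc2Cl)c2cocc12
F0 | step 5 | none | none
F3 | step 3 | methyl 2-[4-(phenylethynyl)furan-3-carbonyl]benzoate | COC(=O)c1ccccc1C(=O)c1cocc1C#Cc1ccccc1
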